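| flask | electrophile | nucleophile | free base | remark | time |
|---|---|---|---|---|---|
| dawn | 0.50 M | 0.40 M | 1 M | run made earlier |  |
| summer | 0.50 M | 0.20 M | 1 M | run made earlier |  |
| autumn | 0.50 M | 0.30 M | 1 M | run made earlier |  |
| eta | 0.50 M | 0.400 M (fed, over 20 h) | 1.00 M | all else is in the flask from the start; the feed brings no volume worth counting | 50 h |
| zeta | 0.50 M | 0.400 M | 1.00 M | everything together at the start | 50 h |
| gamma | 0.50 M (fed, over 20 h) | 0.400 M | 1.00 M | all else is in the flask from the start; the feed brings no volume worth counting | 50 h |

| dawn: time / h | dawn: product / % | summer: time / h | summer: product / % | autumn: time / h | autumn: product / % |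
|---|---|---|---|---|---|
| 12.0 | 29 | 15.0 | 18 | 8.00 | 21 |
| 25.0 | 34 | 30.0 | 26 | 20.0 | 30 |
| 40.0 | 41 | 50.0 | 21 | 40.0 | 33 |
| 48.0 | 39 | 60.0 | 26 | 60.0 | 32 |

(standard deviation of a reading: 2 percentage points)

1. the flask with the highest amount of product, in percent of the electrophile charged ("all alike" if they lie within 1.5 percentage points) (eta / zeta / gamma / all alike)
2. final product, as a percentage of the electrophile charged, in eta
3. final product, as a percentage of the electrophile charged, in zeta
4. final product, as a percentage of the electrophile charged, in gamma

- what was read earlier has a scatter of 2 percentage points, one standard deviation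
- reactions considered so far: electrophile <-> dormant form; 2 nucleophile -> homo dimer; acid set free + free base <-> salt of the base; electrophile + nucleophile -> acid set free + product; nucleophile + acid set free <-> protonated nucleophile

- Slowness was my way in. The dawn run took 40.0 h to read 41 % of product, and at 48.0 h it read 39 %.
- So I asked what else used the nucleophile during those hours. Homo dimer forms at a rate that goes with the square of nucleophile. Coupling to product goes with nucleophile times electrophile. At any moment the rate of coupling over the rate of homo dimer formation, the selectivity factor, follows electrophile over nucleophile.
- The last dawn readings gave 50.0 %. I called this the nucleophile yield, the plateau product per nucleophile charged.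
- First setting, the nucleophile charge. By hand, a lower charge at the same electrophile should favour coupling and raise the yield. The readings agreed: autumn gave 54.2 % and summer 60.8 %, above dawn.
- Second setting, feeding nucleophile. Eta should hold nucleophile low, so I lent it the summer yield, which gave 48.7 % of the electrophile. Zeta repeats dawn, so the dawn yield gave 40.0 %.
- Third setting, feeding electrophile. Gamma starts with the nucleophile charge and no electrophile, so its selectivity factor starts low. I expected a yield below dawn's.
- The forecast named eta, with 46 %, 39 % and 23 % for eta, zeta and gamma. On gamma it said: “Feeding electrophile leaves nucleophile concentrated and starved of partner”. My eta figure stood above its figure.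
- The flasks gave 43.8 % in eta, 36.8 % in zeta and 15.0 % in gamma, so eta led. The forecast for gamma stood 8 percentage points too high.

    electrophile ⇌ dormant form (K = 0.350, k = 4.40 × 10⁻⁴ min⁻¹)
    2 nucleophile → homo dimer (k = 0.0110 L mol⁻¹ min⁻¹)
    acid set free + free base ⇌ salt of the base (K = 31000 L mol⁻¹, k = 0.110 L mol⁻¹ min⁻¹)
    electrophile + nucleophile → acid set free + product (k = 0.00560 L mol⁻¹ min⁻¹)
    nucleophile + acid set free ⇌ protonated nucleophile, settled at all times (K = 450 L mol⁻¹)

- Read at 50.0 h, the nucleophile yield came to 54.7 % in eta, below the yield read from the summer run, and to 18.8 % in gamma. Among the steps removed in simulated runs, the loss to homo dimer had the largest single effect on the gap between eta and gamma. Without it, that gap went from 29 points to −1 point. The neighbour flask, eta with 0.68 M of nucleophile, reached 57.2 % of product, yet its yield dropped to 42.1 %.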